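## The problem

Target 23 is a daucane-type sesquiterpene ester. A cyclopentane (C1–C2–C3–C4–C5) is fused through the C1–C5 bond to a cycloheptene (C5–C6–C7=C8–C9–C10–C1). C1 is quaternary and carries a methyl, C4 is a tertiary carbinol with an isopropyl group, C8 carries a methyl, and the allylic C6 oxygen is esterified with isovanillic acid (3-hydroxy-4-methoxybenzoic acid).

The four stereocentres C1, C4, C5 and C6 are contiguous and crowd around C5. C1–CH3, H-5 and the isopropyl group lie on one face; the C4 hydroxyl and the C6 oxygen lie on the other. C1 matters most, because an all-carbon quaternary fusion centre cannot be corrected later. Once C1 is set, C5 is the α-carbon of a C4 (or C6) carbonyl and can settle into the cis fusion. C4 can then be set by addition to the convex face of a C4 ketone, and C6 by hydride addition to a C6 enone.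

The fragile elements are the tertiary alcohol β to C6 (retro-aldol or dehydration once C6 is a ketone), the ionisable allylic ester, the free phenol, and the C7=C8 alkene, which must survive every reduction. The ester is therefore introduced last.

The feature that opens the route is that C4 is bonded to C5 and C5–C1 can be an alkene of a cycloheptadiene. With C4 as a carbonyl, the five-membered ring is a cyclopentenone whose C1–C2 bond is the σ-bond of a 4π electrocyclisation of a pentadienyl cation C2–C3–C4–C5–C1. An oxygen on C6, next to that cation, is placed to decide the sense of conrotation and hence C1.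

## Retrosynthesis

**Ester and phenol.** The C6–O acyl bond is cut first: 23 comes from aryl silyl ether 22, and 22 from alcohol 18 and acid 21 (one step from isovanillic acid 19). The ester is the most labile group and the free phenol would compete in the acylation. A phenolic silyl ether comes off with buffered fluoride without touching the benzoate or the alkene. The forward step must acylate a secondary hydroxyl next to a tertiary one.

**C6 configuration.** Alcohol 18 is traced to enone 17 and then to its C6 epimer, diol 16. The C6 centre that steers the key step is opposite to that of the target. It is inverted by oxidation and 1,2-reduction from the convex face. Direct displacement would need attack from the concave side, next to the quaternary C4. Diol 16 comes from silyl ether 15.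

**C4–isopropyl bond.** Carbinol 15 is cut to ketone 14 and an isopropyl nucleophile. This makes C4 the carbonyl that the electrocyclisation produces anyway and keeps the cyclisation substrate small. Ketone 14 comes from enone 13 by saturating C2=C3. The forward addition must outrun enolisation and come from the convex face.

**C1–C2 bond (key cut).** Opening the cyclopentenone of 13 at C1–C2 and returning the C4 carbonyl to an enol ester leads, through dienyl acetate 12 and allenyl acetate 11, to propargylic acetate 10. This cut removes one ring and two stereocentres but leaves the seven-membered ring, the C6 oxygen, C7=C8 and both methyls in place. The cuts at C1–C5 or C1–C10 (below) do not. The forward step must close at a fully substituted alkene terminus and pass the C6 configuration on to C1.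

**C4–C5 bond.** Enyne 10 is cut between the alkyne and the ring to alkenyl iodide 8 and propargyl acetate 9. Iodide 8 comes from alcohol 7, and 7 from iodo dienone 6 by enantioselective reduction. Reduction precedes coupling because 2-halo enones are the best-behaved substrates for oxazaborolidine reduction.

**Seven-membered ring.** Iodide 6 comes from the symmetric dienone 5, whose two enone arms are equivalent, so iodination raises no regiochemical question. Dienone 5 is traced through 4, 3 and 2 to cycloheptanone 1. Both methyls enter by conjugate addition and the unsaturation is restored by dehydrogenation.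

## Roads not taken

**Alternative 1:** The cut is at C1–C5 and C9–C10, opening both rings to the acyclic ene-vinylcyclopropane A2, in which C4 already carries its isopropyl group and a silylated oxygen. In the forward step [Rh(CO)2Cl]2 would cleave the less substituted bond of the methylcyclopropane and insert the tethered 1,1-disubstituted alkene in a (5+2) cycloaddition to give bicycle A1.
- Merits: the whole skeleton forms in one step, tethered (5+2) reactions normally give the cis fusion, and the C4 carbinol is not made by adding a branched nucleophile to a hindered ketone. In that last respect this road is better than the chosen one, which depends on a lanthanide-promoted Grignard addition (step 11).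
- Weak points: the two-carbon partner is a 1,1-disubstituted alkene that must form quaternary C1, the least reactive partner class for this cycloaddition. C1 and C5 would be controlled only by the remote C4 centre. A1 has its alkene at C6=C7, C8 as an sp3 centre and no oxygen at C6, so an allylic oxidation with transposition and control of C6 would still be needed. A2 also needs a stereodefined cyclopropane.
- Comparison: the chosen plan offers a cyclisation on a tested substrate class, a C6 oxygen present from the start that also controls C1, and a seven-membered ring taken from a commodity ketone.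

**Alternative 2:** The cut at C1–C10 and C7–C8 removes the seven-membered ring and leads to cyclopentenyl siloxydiene A4 and vinyl diazoester A5. In the forward step Rh2(DOSP)4 of the handedness that delivers A3 would turn A5 into a vinylcarbenoid that cyclopropanates the terminal silyl enol ether alkene of A4 (C7–C8). Cope rearrangement of the cis-divinylcyclopropane would then form C1–C10 and give cycloheptadiene A3.
- Merits: it is convergent and catalyst-controlled, siloxydienes are good partners, and C4 is again pre-formed. It is more convergent than the chosen plan.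
- Weak points: the Cope step must create quaternary C1 from a tetrasubstituted alkene terminus in a boat transition state, and catalyst and C4 may be mismatched. A3 has an ester where the C8 methyl belongs, its alkene at C8=C9 instead of C7=C8, and C5 locked in an enol ether, so C5–H and C6–OH are still unset.
- Comparison: the redox and transposition steps after the key step would cost more than the convergence saves. Enone 13 already has both methyls, C7=C8 and the C6 oxygen.

**Alternative 3:** Both rings are opened (C1–C5 and C7–C8) to the acyclic vinyl diazoketone A7. A chiral dirhodium carboxylate such as Rh2(DOSP)4, of the sense that gives A6 as drawn, would cyclopropanate the tethered trisubstituted alkene (C1–C5, creating the quaternary centre). The cis-divinylcyclopropane would rearrange (C7–C8) to dienone A6.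
- Merits: it is the shortest path from a chain to the bare bicyclic skeleton, and the quaternary centre forms in a cyclopropanation that tolerates substitution. In step count to the skeleton it beats the chosen plan.
- Weak points: enantiocontrol in intramolecular cyclopropanation of diazoketones with this catalyst family is generally modest. A6 has no oxygen at C6, has C5 as an alkene carbon, and carries a C9=C10 alkene the target lacks while C8 is sp3. It would need γ-oxidation, selective removal of one alkene and migration of unsaturation to C7=C8.
- Comparison: the chosen plan's key product has every oxygen and alkene of the core in its final position or one redox step away.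

Key step: step 9

Assumption: the configuration is taken exactly as encoded in the SMILES, i.e. the cis-fused isomer with C1–CH3 and H-5 syn and both oxygens anti to them, (1R,4R,5S,6R) in the locants used here.

Names of bicyclic compounds use the skeleton locants defined above on a bicyclo[5.3.0]decane frame (C1 and C5 fusion atoms, C2–C4 in the five-membered ring, C6–C10 in the seven-membered ring). These are not von Baeyer locants.

## Route

Step 1
Reactants: 1 cycloheptanone
Product: 2 cyclohepta-2,6-dien-1-one
Conditions: IBX (2.5 equiv), PhF/DMSO (2:1), 70 °C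
Reagents that add atoms: none
Why: IBX dehydrogenation of a ketone through its enol; with about 2.5 equivalents the second unsaturation forms on the other side of the carbonyl, and the temperature is held below that at which tropone forms.

Step 2
Reactants: 2 cyclohepta-2,6-dien-1-one
Product: 3 6-methylcyclohept-2-en-1-one (racemic)
Conditions: Me2CuLi (1.1 equiv, from MeLi and CuI), Et2O, −78 °C; then aq NH4Cl
Reagents that add atoms: lithium dimethylcuprate, [Li+].C[Cu-]C
Why: Gilman conjugate addition to one arm of the cross-conjugated dienone; the dienolate formed is inert to a second addition, so the mono-adduct should result, and its stereocentre is erased in step 4.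

Step 3
Reactants: 3 6-methylcyclohept-2-en-1-one
Product: 4 3,6-dimethylcycloheptan-1-one (cis/trans mixture)
Conditions: Me2CuLi (1.5 equiv, from MeLi and CuI), Et2O, −78 to −20 °C; then aq NH4Cl
Reagents that add atoms: lithium dimethylcuprate, [Li+].C[Cu-]C
Why: Second Gilman conjugate addition to the remaining enone; both diastereomers converge in step 4.

Step 4
Reactants: 4 3,6-dimethylcycloheptan-1-one
Product: 5 3,6-dimethylcyclohepta-2,6-dien-1-one
Conditions: IBX (3 equiv), PhF/DMSO (2:1), 70–75 °C
Reagents that add atoms: none
Why: Twofold IBX dehydrogenation; on each side the only β-carbon is the methyl-bearing one, so both alkenes form towards the methyls, both stereocentres vanish and a symmetric achiral dienone results.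

Step 5
Reactants: 5 3,6-dimethylcyclohepta-2,6-dien-1-one
Product: 6 2-iodo-3,6-dimethylcyclohepta-2,6-dien-1-one
Conditions: I2 (1.05 equiv), pyridine/CH2Cl2 (1:1), DMAP (0.1 equiv), 0 °C to rt
Reagents that add atoms: iodine, [I][I]
Why: α-Iodination of an enone with iodine and pyridine (addition to the enone then base-induced elimination), a reaction established for β-methyl cycloalkenones; the two arms of 5 are equivalent and one equivalent of iodine should hold the reaction at the mono-iodide.

Step 6
Reactants: 6 2-iodo-3,6-dimethylcyclohepta-2,6-dien-1-one
Product: 7 (S)-2-iodo-3,6-dimethylcyclohepta-2,6-dien-1-ol (the carbinol carbon becomes C6)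
Conditions: (R)-2-methyl-CBS-oxazaborolidine (0.2 equiv), catecholborane (1.5 equiv), toluene, −78 °C; then MeOH, aq NaOH
Reagents that add atoms: none
Why: Corey–Bakshi–Shibata reduction; as with 2-halocycloalkenones, the carbonyl should bind the catalyst anti to the larger iodine-bearing alkenyl arm, so the (R)-catalyst should deliver hydride to the face that gives the (S)-carbinol. Catecholborane at low temperature leaves the alkenes alone.

Step 7
Reactants: 7 (S)-2-iodo-3,6-dimethylcyclohepta-2,6-dien-1-ol
Product: 8 (S)-tert-butyl[(2-iodo-3,6-dimethylcyclohepta-2,6-dien-1-yl)oxy]dimethylsilane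
Conditions: TBSCl (1.3 equiv), imidazole, DMF, rt
Reagents that add atoms: tert-butyldimethylsilyl chloride, CC(C)(C)[Si](C)(C)Cl
Why: Imidazole-promoted silylation of a secondary alcohol; the bulky ether later shields one ring face and keeps the oxygen from attacking the gold-activated alkyne.

Step 8
Reactants: 8 (S)-tert-butyl[(2-iodo-3,6-dimethylcyclohepta-2,6-dien-1-yl)oxy]dimethylsilane; 9 propargyl acetate
Product: 10 3-[(7S)-7-(tert-butyldimethylsilyloxy)-2,5-dimethylcyclohepta-1,5-dien-1-yl]prop-2-yn-1-yl acetate
Conditions: PdCl2(PPh3)2 (5 mol%), CuI (10 mol%), i-Pr2NH, THF, rt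
Reagents that add atoms: none
Why: Sonogashira coupling (oxidative addition of zerovalent palladium to the alkenyl iodide, transmetalation from the copper acetylide, reductive elimination); propargylic acetates and silyl ethers tolerate these conditions and the stereocentre is not involved. The three carbons of 9 become C4, C3 and C2.

Step 9
Reactants: 10 3-[(7S)-7-(tert-butyldimethylsilyloxy)-2,5-dimethylcyclohepta-1,5-dien-1-yl]prop-2-yn-1-yl acetate
Product: 13 (1R,5S,6S)-6-(tert-butyldimethylsilyloxy)-1,8-dimethylbicyclo[5.3.0]deca-2,7-dien-4-one, via allenyl acetate 11 (not isolated), via cyclopentadienyl acetate 12 (not isolated)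
Conditions: Ph3PAuCl (5 mol%), AgSbF6 (5 mol%), CH2Cl2 saturated with H2O, 0 °C to rt
Reagents that add atoms: none
Why: The cationic monovalent gold complex formed from Ph3PAuCl and AgSbF6 activates the alkyne, the acetate carbonyl attacks C4 and a 3,3-acyloxy shift gives carboxyallene 11, whose gold complex is a 3-aurated 4-acetoxy pentadienyl cation over C2–C3–C4–C5–C1. Conrotatory 4π electrocyclisation (Nazarov closure) joins the unsubstituted terminus C2 to the methyl-bearing terminus C1 and closes the five-membered ring with its quaternary centre. A 1,2-hydride shift from C2 to the carbene-like C3 with loss of gold gives dienyl acetate 12, and water cleaves the enol acetate with protonation at C5 to give enone 13. The closest known reaction type is the tandem 3,3-rearrangement and Nazarov cyclisation of 5-acyloxy-1-en-3-ynes to cyclopentenones under Ph3PAuCl/AgSbF6 in wet CH2Cl2, which includes cycloalkenyl substrates that give cis-fused bicyclic enones. C1 is controlled by the C6 stereocentre: the silyloxy group should sit pseudoaxially to avoid allylic strain with the C4 substituent on C5 and so cover one face of the C5=C1 alkene, favouring the conrotation that brings C2 to the opposite face and leaves methyl and silyloxy cis. C5 is set in the last protonation and should be cis, because a nearly planar cyclopentenone trans-fused to a cycloheptene is strained and the centre can in any case epimerise towards the cis isomer. The step needs the 3,3-shift to win over a 1,2-acyloxy shift, which the internal alkenyl-substituted alkyne secures, and the hydride to come from C2, the only hydrogen-bearing carbon next to C3.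

Step 10
Reactants: 13 (1R,5S,6S)-6-(tert-butyldimethylsilyloxy)-1,8-dimethylbicyclo[5.3.0]deca-2,7-dien-4-one
Product: 14 (1R,5S,6S)-6-(tert-butyldimethylsilyloxy)-1,8-dimethylbicyclo[5.3.0]dec-7-en-4-one
Conditions: [(Ph3P)CuH]6 (0.4 equiv), H2O (5 equiv), benzene, rt
Reagents that add atoms: none
Why: Conjugate reduction by a phosphine-stabilised copper hydride: hydride adds to C2 of the enone only, and isolated trisubstituted alkenes and silyl ethers are untouched. Water protonates the copper enolate at C3, so no base is present that could epimerise C5 or eliminate the β-silyloxy group.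

Step 11
Reactants: 14 (1R,5S,6S)-6-(tert-butyldimethylsilyloxy)-1,8-dimethylbicyclo[5.3.0]dec-7-en-4-one
Product: 15 (1R,4R,5S,6S)-6-(tert-butyldimethylsilyloxy)-4-isopropyl-1,8-dimethylbicyclo[5.3.0]dec-7-en-4-ol
Conditions: i-PrMgCl (3 equiv), LaCl3·2LiCl (1 equiv), THF, −78 to 0 °C; then aq NH4Cl
Reagents that add atoms: isopropylmagnesium chloride, CC(C)[Mg]Cl
Why: Lanthanide-promoted Grignard 1,2-addition; LaCl3·2LiCl suppresses enolisation and β-hydride reduction by the secondary Grignard reagent. C4 is set by attack on the convex face of the cis-fused bicycle (the face of H-5 and the angular methyl, anti to the C5–C6 bond and the seven-membered ring), which puts isopropyl on that face and hydroxyl on the other.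

Step 12
Reactants: 15 (1R,4R,5S,6S)-6-(tert-butyldimethylsilyloxy)-4-isopropyl-1,8-dimethylbicyclo[5.3.0]dec-7-en-4-ol
Product: 16 (1R,4R,5S,6S)-4-isopropyl-1,8-dimethylbicyclo[5.3.0]dec-7-ene-4,6-diol
Conditions: TBAF (3 equiv), THF, rt to 45 °C
Reagents that add atoms: none
Why: Fluoride cleavage of the silyl ether; the tertiary alcohol and the alkene are inert and no stereocentre is touched.

Step 13
Reactants: 16 (1R,4R,5S,6S)-4-isopropyl-1,8-dimethylbicyclo[5.3.0]dec-7-ene-4,6-diol
Product: 17 (1R,4R,5R)-4-hydroxy-4-isopropyl-1,8-dimethylbicyclo[5.3.0]dec-7-en-6-one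
Conditions: Dess–Martin periodinane (1.3 equiv), NaHCO3, CH2Cl2, 0 °C
Reagents that add atoms: none
Why: Dess–Martin oxidation of the secondary allylic alcohol to the enone; the tertiary hydroxyl cannot be oxidised, and the buffered non-basic medium is meant to spare the β-hydroxy ketone from retro-aldol cleavage and C5 from epimerisation (the C5 descriptor changes only through priorities).

Step 14
Reactants: 17 (1R,4R,5R)-4-hydroxy-4-isopropyl-1,8-dimethylbicyclo[5.3.0]dec-7-en-6-one
Product: 18 (1R,4R,5S,6R)-4-isopropyl-1,8-dimethylbicyclo[5.3.0]dec-7-ene-4,6-diol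
Conditions: NaBH4 (1.5 equiv), CeCl3·7H2O (1.2 equiv), MeOH, −78 °C
Reagents that add atoms: none
Why: Luche 1,2-reduction of the enone. Hydride should add to C6 from the convex face (the side of H-5, anti to C4 on the neighbouring carbon), giving the 6R carbinol with its oxygen on the face of the C4 hydroxyl, which is the net inversion of the centre used in step 9.

Step 15
Reactants: 19 isovanillic acid
Product: 21 3-(tert-butyldimethylsilyloxy)-4-methoxybenzoic acid, via bis-silyl derivative 20 (not isolated)
Conditions: TBSCl (2.5 equiv), imidazole, DMF, rt; then AcOH/THF/H2O (3:1:1), rt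
Reagents that add atoms: tert-butyldimethylsilyl chloride, CC(C)(C)[Si](C)(C)Cl
Why: Exhaustive silylation, then selective hydrolysis of the labile silyl ester under mild aqueous acid, which leaves the aryl silyl ether; a standard way to mask the phenol of a hydroxybenzoic acid.

Step 16
Reactants: 18 (1R,4R,5S,6R)-4-isopropyl-1,8-dimethylbicyclo[5.3.0]dec-7-ene-4,6-diol; 21 3-(tert-butyldimethylsilyloxy)-4-methoxybenzoic acid
Product: 22 (1R,4R,5S,6R)-4-hydroxy-4-isopropyl-1,8-dimethylbicyclo[5.3.0]dec-7-en-6-yl 3-(tert-butyldimethylsilyloxy)-4-methoxybenzoate
Conditions: EDC·HCl (1.5 equiv), DMAP (1 equiv), CH2Cl2, rt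
Reagents that add atoms: none
Why: Steglich esterification (carbodiimide activation, acyl transfer through DMAP); only the secondary C6 hydroxyl reacts because the tertiary C4 hydroxyl is too hindered, and C6 keeps its configuration since its C–O bond is not broken.

Step 17
Reactants: 22 (1R,4R,5S,6R)-4-hydroxy-4-isopropyl-1,8-dimethylbicyclo[5.3.0]dec-7-en-6-yl 3-(tert-butyldimethylsilyloxy)-4-methoxybenzoate
Product: 23 (1R,4R,5S,6R)-4-hydroxy-4-isopropyl-1,8-dimethylbicyclo[5.3.0]dec-7-en-6-yl 3-hydroxy-4-methoxybenzoate (CNP0210850.1)
Conditions: TBAF (1.1 equiv), AcOH (1.2 equiv), THF, 0 °C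
Reagents that add atoms: none
Why: Buffered fluoride cleaves an aryl silyl ether quickly at 0 °C; acetic acid keeps the medium non-basic so the allylic benzoate is neither cleaved nor shifted.

## Compound list

1 | cycloheptanone | O=C1CCCCCC1 | starting material
2 | cyclohepta-2,6-dien-1-one | O=C1C=CCCC=C1 | intermediate
3 | 6-methylcyclohept-2-en-1-one (racemic) | O=C1C=CCCC(C)C1 | intermediate
4 | 3,6-dimethylcycloheptan-1-one (cis/trans mixture) | O=C1CC(C)CCC(C)C1 | intermediate
5 | 3,6-dimethylcyclohepta-2,6-dien-1-one | O=C1C=C(C)CCC(C)=C1 | intermediate
6 | 2-iodo-3,6-dimethylcyclohepta-2,6-dien-1-one | O=C1C=C(C)CCC(C)=C1I | intermediate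
7 | (S)-2-iodo-3,6-dimethylcyclohepta-2,6-dien-1-ol | CC1=C(I)[C@@H](O)C=C(C)CC1 | intermediate
8 | (S)-tert-butyl[(2-iodo-3,6-dimethylcyclohepta-2,6-dien-1-yl)oxy]dimethylsilane | CC1=C(I)[C@@H](O[Si](C)(C)C(C)(C)C)C=C(C)CC1 | intermediate
9 | propargyl acetate (prop-2-yn-1-yl acetate) | CC(=O)OCC#C | starting material
10 | 3-[(7S)-7-(tert-butyldimethylsilyloxy)-2,5-dimethylcyclohepta-1,5-dien-1-yl]prop-2-yn-1-yl acetate | CC(=O)OCC#CC1=C(C)CCC(C)=C[C@@H]1O[Si](C)(C)C(C)(C)C | intermediate
11 | 1-[(7S)-7-(tert-butyldimethylsilyloxy)-2,5-dimethylcyclohepta-1,5-dien-1-yl]propa-1,2-dien-1-yl acetate (allenyl acetate, not isolated) | C=C=C(OC(C)=O)C1=C(C)CCC(C)=C[C@@H]1O[Si](C)(C)C(C)(C)C | intermediate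
12 | (1R,6S)-6-(tert-butyldimethylsilyloxy)-1,8-dimethylbicyclo[5.3.0]deca-2,4,7-trien-4-yl acetate (cyclopentadienyl acetate, C2=C3 and C4=C5, not isolated) | CC(=O)OC1=C2[C@@H](O[Si](C)(C)C(C)(C)C)C=C(C)CC[C@]2(C)C=C1 | intermediate
13 | (1R,5S,6S)-6-(tert-butyldimethylsilyloxy)-1,8-dimethylbicyclo[5.3.0]deca-2,7-dien-4-one (cis-fused; C1–CH3, H-5 and silyloxy on one face) | O=C1C=C[C@@]2(C)CCC(C)=C[C@H](O[Si](C)(C)C(C)(C)C)[C@@H]12 | intermediate
14 | (1R,5S,6S)-6-(tert-butyldimethylsilyloxy)-1,8-dimethylbicyclo[5.3.0]dec-7-en-4-one | O=C1CC[C@@]2(C)CCC(C)=C[C@H](O[Si](C)(C)C(C)(C)C)[C@@H]12 | intermediate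
15 | (1R,4R,5S,6S)-6-(tert-butyldimethylsilyloxy)-4-isopropyl-1,8-dimethylbicyclo[5.3.0]dec-7-en-4-ol | CC(C)[C@]1(O)CC[C@@]2(C)CCC(C)=C[C@H](O[Si](C)(C)C(C)(C)C)[C@@H]12 | intermediate
16 | (1R,4R,5S,6S)-4-isopropyl-1,8-dimethylbicyclo[5.3.0]dec-7-ene-4,6-diol | CC(C)[C@]1(O)CC[C@@]2(C)CCC(C)=C[C@H](O)[C@@H]12 | intermediate
17 | (1R,4R,5R)-4-hydroxy-4-isopropyl-1,8-dimethylbicyclo[5.3.0]dec-7-en-6-one | CC(C)[C@]1(O)CC[C@@]2(C)CCC(C)=CC(=O)[C@@H]12 | intermediate
18 | (1R,4R,5S,6R)-4-isopropyl-1,8-dimethylbicyclo[5.3.0]dec-7-ene-4,6-diol | CC(C)[C@]1(O)CC[C@@]2(C)CCC(C)=C[C@@H](O)[C@@H]12 | intermediate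
19 | isovanillic acid (3-hydroxy-4-methoxybenzoic acid) | COc1ccc(C(=O)O)cc1O | starting material
20 | tert-butyldimethylsilyl 3-(tert-butyldimethylsilyloxy)-4-methoxybenzoate (not isolated) | COc1ccc(C(=O)O[Si](C)(C)C(C)(C)C)cc1O[Si](C)(C)C(C)(C)C | intermediate
21 | 3-(tert-butyldimethylsilyloxy)-4-methoxybenzoic acid | COc1ccc(C(=O)O)cc1O[Si](C)(C)C(C)(C)C | intermediate
22 | (1R,4R,5S,6R)-4-hydroxy-4-isopropyl-1,8-dimethylbicyclo[5.3.0]dec-7-en-6-yl 3-(tert-butyldimethylsilyloxy)-4-methoxybenzoate | COc1ccc(C(=O)O[C@@H]2C=C(C)CC[C@]3(C)CC[C@@](O)(C(C)C)[C@H]23)cc1O[Si](C)(C)C(C)(C)C | intermediate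
23 | (1R,4R,5S,6R)-4-hydroxy-4-isopropyl-1,8-dimethylbicyclo[5.3.0]dec-7-en-6-yl 3-hydroxy-4-methoxybenzoate | COc1ccc(C(=O)O[C@@H]2C=C(C)CC[C@]3(C)CC[C@@](O)(C(C)C)[C@H]23)cc1O | target

## Step count and least certain steps

Total: 17 steps. Longest linear sequence: 16 steps (1–14, 16, 17) from cycloheptanone; step 15 is a one-step side branch.

**Step 9 (key step).** Four things may go wrong.
- The primary propargylic acetate may rearrange slowly or by a 1,2-acyloxy shift.
- Torquoselectivity may be poor, since the controlling C6 centre sits on the carbon next to the bond-forming terminus and not on it.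
- The cationic intermediates may ionise the doubly allylic C6–O bond or lose a proton from C6 instead of shifting hydride from C2.
- Protonation at C5 may give some trans fusion.

Fallback (silicon-directed Nazarov cyclisation, same C1–C2 bond, no gold): it sets out from iodide 8. Iodine–lithium exchange (t-BuLi, Et2O, −78 °C) and acylation with (E)-N-methoxy-N-methyl-3-(trimethylsilyl)acrylamide would give (S,E)-1-[7-(tert-butyldimethylsilyloxy)-2,5-dimethylcyclohepta-1,5-dien-1-yl]-3-(trimethylsilyl)prop-2-en-1-one F1. FeCl3 in CH2Cl2 at −30 °C should then close the ring by the same conrotatory process. The β-silicon effect fixes the new alkene at C2=C3 with loss of the silyl group, and protonation at C5 returns the route to 13.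

**Step 6.** Both carbonyl substituents are alkenyl groups, so enantioface discrimination may be weaker than for simple 2-iodocycloalkenones. Fallback: it sets out from 6. Luche reduction (NaBH4, CeCl3·7H2O, MeOH, −40 °C) would give racemic 2-iodo-3,6-dimethylcyclohepta-2,6-dien-1-ol F2. Kinetic resolution with Burkholderia cepacia lipase and vinyl acetate (MTBE, rt) should acylate the (R)-enantiomer, as with simple 2-halocycloalkenols, to (R)-2-iodo-3,6-dimethylcyclohepta-2,6-dien-1-yl acetate F3. The remaining (S)-alcohol is 7, where the route is rejoined.

**Step 11.** The secondary Grignard reagent may enolise the ketone (with loss of C5 integrity or β-elimination of the silyloxy group) or reduce it by β-hydride transfer, and the facial preference rests on a convex-face argument only. Fallback: it sets out from 14. Addition of isopropenylmagnesium bromide with CeCl3 (THF, −78 °C), a smaller sp2 nucleophile without β-hydrogens, would give (1R,4S,5S,6S)-6-(tert-butyldimethylsilyloxy)-1,8-dimethyl-4-(prop-1-en-2-yl)bicyclo[5.3.0]dec-7-en-4-ol F4. Hydrogenation of the 1,1-disubstituted alkene alone with RhCl(PPh3)3 and H2 (benzene, rt) returns to 15.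

**Step 14 (with step 13).** At the β-hydroxy ketone stage retro-aldol cleavage or epimerisation at C5 may erode material, and hydride may attack C6 from the wrong face and regenerate 16. Fallback: it sets out from 16. Mitsunobu esterification with acid 21 (PPh3, DIAD, toluene, 0 °C to rt) would invert C6 and form the ester in one operation, returning at 22 and bypassing 17 and 18. No new compound is made. This displacement has to come from the concave side, which is why it is the reserve and not the first choice.

**Step 4.** The second dehydrogenation may stall, or oxidation may run on towards the tropone. Fallback: it sets out from 4.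
- Lithium diisopropylamide (LiN(i-Pr)2) and TMSCl (THF, −78 °C) would give trimethyl[(3,6-dimethylcyclohept-1-en-1-yl)oxy]silane F5.
- Saegusa–Ito oxidation (Pd(OAc)2, MeCN, rt) would give 3,6-dimethylcyclohept-2-en-1-one F6.
- Kinetic deprotonation on the saturated α′ side and silylation (LiN(i-Pr)2, TMSCl) would give trimethyl[(3,6-dimethylcyclohepta-1,6-dien-1-yl)oxy]silane F7.
- A second Pd(OAc)2 oxidation returns to 5.

## Further compounds

F1 | step 9 | (S,E)-1-[7-(tert-butyldimethylsilyloxy)-2,5-dimethylcyclohepta-1,5-dien-1-yl]-3-(trimethylsilyl)prop-2-en-1-one | C[Si](C)(C)/C=C/C(=O)C1=C(C)CCC(C)=C[C@@H]1O[Si](C)(C)C(C)(C)C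
F2 | step 6 | racemic 2-iodo-3,6-dimethylcyclohepta-2,6-dien-1-ol | CC1=C(I)C(O)C=C(C)CC1
F3 | step 6 | (R)-2-iodo-3,6-dimethylcyclohepta-2,6-dien-1-yl acetate | CC(=O)O[C@@H]1C=C(C)CCC(C)=C1I
F4 | step 11 | (1R,4S,5S,6S)-6-(tert-butyldimethylsilyloxy)-1,8-dimethyl-4-(prop-1-en-2-yl)bicyclo[5.3.0]dec-7-en-4-ol | C=C(C)[C@]1(O)CC[C@@]2(C)CCC(C)=C[C@H](O[Si](C)(C)C(C)(C)C)[C@@H]12
F0 | step 14 | none | none
F5 | step 4 | trimethyl[(3,6-dimethylcyclohept-1-en-1-yl)oxy]silane | C[Si](C)(C)OC1=CC(C)CCC(C)C1
F6 | step 4 | 3,6-dimethylcyclohept-2-en-1-one | O=C1C=C(C)CCC(C)C1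
F7 | step 4 | trimethyl[(3,6-dimethylcyclohepta-1,6-dien-1-yl)oxy]silane | C[Si](C)(C)OC1=CC(C)CCC(C)=C1
A1 | alternative 1 | cis-fused triethylsilyl ether of 4-isopropyl-1,8-dimethylbicyclo[5.3.0]dec-6-en-4-ol, product of the (5+2) cycloaddition | C1=C[C@@H](C)CC[C@]2(C)CC[C@@](O[Si](CC)(CC)CC)(C(C)C)[C@H]12
A2 | alternative 1 | ene-vinylcyclopropane: triethylsilyl ether of (E)-3-isopropyl-6-methyl-1-(trans-2-methylcyclopropyl)hepta-1,6-dien-3-ol | C=C(C)CC[C@@](O[Si](CC)(CC)CC)(C(C)C)/C=C/[C@H]1C[C@@H]1C
A3 | alternative 2 | fused cycloheptadiene with C8 methyl ester, C5=C6 silyl enol ether and C4 triethylsilyl ether, product of the cyclopropanation–Cope sequence | COC(=O)C1=CC[C@]2(C)CC[C@@](O[Si](CC)(CC)CC)(C(C)C)C2=C(O[Si](C)(C)C(C)(C)C)C1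
A4 | alternative 2 | cyclopentenyl siloxydiene: 2-[1-(tert-butyldimethylsilyloxy)vinyl]-1-isopropyl-3-methylcyclopent-2-en-1-yl triethylsilyl ether | C=C(O[Si](C)(C)C(C)(C)C)C1=C(C)CC[C@@]1(O[Si](CC)(CC)CC)C(C)C
A5 | alternative 2 | methyl 2-diazobut-3-enoate | C=CC(=[N+]=[N-])C(=O)OC
A6 | alternative 3 | 1,8-dimethylbicyclo[5.3.0]deca-5,9-dien-4-one, product of the intramolecular cyclopropanation–Cope sequence | O=C1CC[C@@]2(C)C=C[C@@H](C)CC=C12
A7 | alternative 3 | (7E,9E)-3-diazo-7-methylundeca-1,7,9-trien-4-one | C=CC(=[N+]=[N-])C(=O)CC/C(C)=C/C=C/C
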